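**Retrosynthetic overview**

- Feature: C3 of the chroman is a benzylic methine bonded to C1′ of ring B (the later quinone) and to the C4 methylene, which ends at C4a of ring A. The C3–C4 pair is therefore a two-carbon unit with one aryl group on each carbon.
- The quinone comes from a ring B 2′-phenol by para-oxidation at C5′. Ring C (the pyran, the only ring that is built) comes from O1–C2 etherification of a ring A phenol with a C2 primary alcohol.
- C2 comes from a one-carbon insertion into a C3–B bond with retention. The C3 boronate comes from a three-component union of a vinylboronate (C3–C4), a ring B aryllithium (C3–C1′) and a ring A aryl triflate (C4–C4a) under chiral palladium catalysis, which sets C3.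
- The ring B donor comes from 2,3-dimethoxyphenol (MOM ether, ortho-lithiation). The ring A triflate comes from 2-hydroxy-4,5-dimethoxybenzaldehyde (benzyl ether, aldehyde to phenol, triflation). Rings A and B are bought as arenes, ring C closes in step 8, and ring B becomes the quinone in step 10.

Key step: step 5

Assumption: the SMILES defines C3 as S, which requires the (S)-boronate. The (Rp,Rp) enantiomer of MandyPhos (1,1′-bis[bis(4-methoxy-3,5-dimethylphenyl)phosphino]-2,2′-bis[α-(dimethylamino)benzyl]ferrocene) is expected to deliver it; this sense is to be checked on the first run by oxidising an aliquot of the boronate to the carbinol, and the mirror-image ligand is used if the check shows the opposite.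

**Route**

Step 1
Reactants: 1 2,3-dimethoxyphenol
Product: 2 1,2-dimethoxy-3-(methoxymethoxy)benzene
Conditions: MOMCl, i-Pr2NEt, CH2Cl2, 0 °C to rt
Reagents that add atoms: chloromethyl methyl ether, COCCl
Why: O-alkylation of the phenol with the reactive α-chloro ether under amine base (acetal protection) installs the group that later directs lithiation and masks the ring B phenol until after ring C is closed.

Step 2
Reactants: 3 2-hydroxy-4,5-dimethoxybenzaldehyde
Product: 4 2-(benzyloxy)-4,5-dimethoxybenzaldehyde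
Conditions: BnBr, K2CO3, DMF, 60 °C
Reagents that add atoms: benzyl bromide, BrCc1ccccc1
Why: Williamson etherification of the only acidic OH gives a phenol protecting group that is orthogonal to MOM and is removed later by hydrogenolysis.

Step 3
Reactants: 4 2-(benzyloxy)-4,5-dimethoxybenzaldehyde
Product: 6 2-(benzyloxy)-4,5-dimethoxyphenol, via aryl formate 5 (not isolated)
Conditions: mCPBA, CH2Cl2, 0 °C to rt; then K2CO3 (cat.), MeOH, rt
Reagents that add atoms: 3-chloroperoxybenzoic acid, OOC(=O)c1cccc(Cl)c1
Why: Baeyer–Villiger (Dakin-type) oxidation, in which the aryl group, made electron-rich by the ortho and para oxygens, migrates in preference to hydrogen to give formate 5; mild methanolysis then frees the phenol without touching the benzyl or methyl ethers.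

Step 4
Reactants: 6 2-(benzyloxy)-4,5-dimethoxyphenol
Product: 7 2-(benzyloxy)-4,5-dimethoxyphenyl trifluoromethanesulfonate
Conditions: Tf2O, pyridine, CH2Cl2, 0 °C
Reagents that add atoms: trifluoromethanesulfonic anhydride, O=S(=O)(OS(=O)(=O)C(F)(F)F)C(F)(F)F
Why: O-sulfonylation of the phenol gives the halide-free electrophile needed for the palladium step.

Step 5
Reactants: 2 1,2-dimethoxy-3-(methoxymethoxy)benzene, 8 vinylboronic acid pinacol ester (2-ethenyl-4,4,5,5-tetramethyl-1,3,2-dioxaborolane), 7 2-(benzyloxy)-4,5-dimethoxyphenyl trifluoromethanesulfonate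
Product: 11 2-[(1S)-2-[2-(benzyloxy)-4,5-dimethoxyphenyl]-1-[3,4-dimethoxy-2-(methoxymethoxy)phenyl]ethyl]-4,4,5,5-tetramethyl-1,3,2-dioxaborolane, via aryllithium 9 (not isolated), via vinyl ate complex 10 (not isolated)
Conditions: 2 (1.0 equiv), n-BuLi (0.95 equiv), THF, 0 °C; 8 (0.95 equiv), 0 °C to rt; Pd(OAc)2 (2 mol %), (Rp,Rp)-MandyPhos (2.4 mol %), 7, THF, 60 °C
Reagents that add atoms: none
Why: n-BuLi lithiates 2 at the single free position ortho to the OMOM group (the stronger director; regiochemistry to be confirmed by a D2O quench) to give halide-free 9, which adds to the boron of 8 to form ate complex 10; oxidative addition of 7 to zerovalent palladium (formed from Pd(OAc)2 and the diphosphine) gives a cationic divalent arylpalladium triflate that binds the vinyl group of 10 and triggers a 1,2-shift of the ring B aryl from boron to C3 anti to palladium (C3–C1′), and reductive elimination from the resulting alkyl(aryl)palladium forms C4–C4a. The closest known reaction type is the enantioselective conjunctive cross-coupling of vinylboron ate complexes derived from aryllithiums with aryl triflates under Pd(OAc)2 and MandyPhos, applied here to two ortho-oxygenated partners. No ring is closed. The C3 stereocentre is set by the catalyst alone: the C2-symmetric ferrocenyl diphosphine decides which face of the bound vinyl group palladium occupies, and the anti-periplanar shift then fixes C3 as S. The step needs the metallate shift to win over direct boron-to-palladium transfer of aryl or vinyl (Suzuki–Miyaura coupling), over migration of a pinacol oxygen and over β-hydride elimination; the halide-free medium (lithiation by deprotonation, triflate as leaving group) keeps palladium cationic and olefin-binding, the electron-rich aryl is the best migrating group on boron, the wide-bite-angle ligand speeds reductive elimination, and n-BuLi is kept below one equivalent of 2 so that no butyl ate complex forms.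

Step 6
Reactants: 11 the (S)-boronate from step 5
Product: 14 (2S)-3-[2-(benzyloxy)-4,5-dimethoxyphenyl]-2-[3,4-dimethoxy-2-(methoxymethoxy)phenyl]propan-1-ol, via chloromethyl ate complex 12 (not isolated), via homologated boronate 13 (not isolated)
Conditions: BrCH2Cl, n-BuLi, THF, −78 °C to rt; then aq. NaOH, H2O2, 0 °C to rt
Reagents that add atoms: bromochloromethane, ClCBr; hydrogen peroxide, OO
Why: Matteson homologation, in which LiCH2Cl made by Br–Li exchange at −78 °C in the presence of 11 adds to boron to give 12, and on warming the secondary benzylic carbon migrates from boron to CH2 with retention as chloride leaves (the carbenoid has gone before the less hindered 13 appears, so a second insertion is avoided); alkaline H2O2 then oxidises the primary C–B bond of 13, which does not involve C3.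

Step 7
Reactants: 14 (2S)-3-[2-(benzyloxy)-4,5-dimethoxyphenyl]-2-[3,4-dimethoxy-2-(methoxymethoxy)phenyl]propan-1-ol
Product: 15 2-[(2S)-3-hydroxy-2-[3,4-dimethoxy-2-(methoxymethoxy)phenyl]propyl]-4,5-dimethoxyphenol
Conditions: H2 (1 atm), Pd/C (10 wt % palladium on carbon), EtOAc/EtOH, rt
Reagents that add atoms: none
Why: Hydrogenolysis of the benzyl ether frees only the ring A phenol, since the MOM acetal, the methyl ethers, the primary alcohol and C3 (which carries no benzylic heteroatom) are inert under neutral conditions.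

Step 8
Reactants: 15 2-[(2S)-3-hydroxy-2-[3,4-dimethoxy-2-(methoxymethoxy)phenyl]propyl]-4,5-dimethoxyphenol
Product: 16 (3S)-3-[3,4-dimethoxy-2-(methoxymethoxy)phenyl]-6,7-dimethoxy-3,4-dihydro-2H-chromene
Conditions: PPh3, DIAD, THF, 0 °C to rt
Reagents that add atoms: none
Why: Intramolecular Mitsunobu etherification, in which the primary alcohol is activated as its alkoxyphosphonium ion and displaced by the ring A phenol in a 6-exo-tet closure (O1–C2) that forms ring C; the ring B phenol is still a MOM ether, so the competing five-membered dihydrobenzofuran cannot form, and C3 is not a reacting centre.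

Step 9
Reactants: 16 (3S)-3-[3,4-dimethoxy-2-(methoxymethoxy)phenyl]-6,7-dimethoxy-3,4-dihydro-2H-chromene
Product: 17 6-[(3S)-6,7-dimethoxy-3,4-dihydro-2H-chromen-3-yl]-2,3-dimethoxyphenol
Conditions: HCl (cat.), MeOH, 50 °C, under argon
Reagents that add atoms: none
Why: Acid-catalysed acetal exchange of the MOM ether with methanol frees the 2′-phenol, while the aryl methyl ethers and the chroman ether survive dilute acid and C3 has no acidic hydrogen at this stage.

Step 10
Reactants: 17 6-[(3S)-6,7-dimethoxy-3,4-dihydro-2H-chromen-3-yl]-2,3-dimethoxyphenol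
Product: 18 5-[(3S)-6,7-dimethoxy-3,4-dihydro-2H-chromen-3-yl]-2,3-dimethoxycyclohexa-2,5-diene-1,4-dione (the target)
Conditions: (KSO3)2NO (2.5 equiv), KH2PO4, acetone/H2O, 0 °C to rt
Reagents that add atoms: potassium nitrosodisulfonate, [K+].[K+].[O]N(S(=O)(=O)[O-])S(=O)(=O)[O-]
Why: Teuber oxidation, in which one nitrosodisulfonate radical removes the phenolic hydrogen, a second couples at the free para carbon C5′ and loss of imidodisulfonate gives the para-quinone; the aryl ethers of ring A are not attacked by this radical, and the phosphate buffer keeps the medium near neutral so that the C3–H next to the quinone is not enolised.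

**Compound list**

1 | 2,3-dimethoxyphenol | COc1cccc(O)c1OC | starting material
2 | 1,2-dimethoxy-3-(methoxymethoxy)benzene | COCOc1cccc(OC)c1OC | intermediate
3 | 2-hydroxy-4,5-dimethoxybenzaldehyde | COc1cc(O)c(C=O)cc1OC | starting material
4 | 2-(benzyloxy)-4,5-dimethoxybenzaldehyde | COc1cc(OCc2ccccc2)c(C=O)cc1OC | intermediate
5 | 2-(benzyloxy)-4,5-dimethoxyphenyl formate | COc1cc(OCc2ccccc2)c(OC=O)cc1OC | intermediate
6 | 2-(benzyloxy)-4,5-dimethoxyphenol | COc1cc(OCc2ccccc2)c(O)cc1OC | intermediate
7 | 2-(benzyloxy)-4,5-dimethoxyphenyl trifluoromethanesulfonate | COc1cc(OCc2ccccc2)c(OS(=O)(=O)C(F)(F)F)cc1OC | intermediate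
8 | vinylboronic acid pinacol ester | C=CB1OC(C)(C)C(C)(C)O1 | starting material
9 | [3,4-dimethoxy-2-(methoxymethoxy)phenyl]lithium | [Li]c1ccc(OC)c(OC)c1OCOC | intermediate
10 | lithium [3,4-dimethoxy-2-(methoxymethoxy)phenyl](ethenyl)(2,3-dimethylbutane-2,3-diolato)borate | [Li+].C=C[B-]1(c2ccc(OC)c(OC)c2OCOC)OC(C)(C)C(C)(C)O1 | intermediate
11 | 2-[(1S)-2-[2-(benzyloxy)-4,5-dimethoxyphenyl]-1-[3,4-dimethoxy-2-(methoxymethoxy)phenyl]ethyl]-4,4,5,5-tetramethyl-1,3,2-dioxaborolane | COc1ccc([C@H](Cc2cc(OC)c(OC)cc2OCc2ccccc2)B2OC(C)(C)C(C)(C)O2)c(OCOC)c1OC | intermediate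
12 | lithium (chloromethyl)[(1S)-2-[2-(benzyloxy)-4,5-dimethoxyphenyl]-1-[3,4-dimethoxy-2-(methoxymethoxy)phenyl]ethyl](2,3-dimethylbutane-2,3-diolato)borate | COc1ccc([C@H](Cc2cc(OC)c(OC)cc2OCc2ccccc2)[B-]2(CCl)OC(C)(C)C(C)(C)O2)c(OCOC)c1OC.[Li+] | intermediate
13 | 2-[(2S)-3-[2-(benzyloxy)-4,5-dimethoxyphenyl]-2-[3,4-dimethoxy-2-(methoxymethoxy)phenyl]propyl]-4,4,5,5-tetramethyl-1,3,2-dioxaborolane | COc1ccc([C@H](Cc2cc(OC)c(OC)cc2OCc2ccccc2)CB2OC(C)(C)C(C)(C)O2)c(OCOC)c1OC | intermediate
14 | (2S)-3-[2-(benzyloxy)-4,5-dimethoxyphenyl]-2-[3,4-dimethoxy-2-(methoxymethoxy)phenyl]propan-1-ol | COc1ccc([C@H](Cc2cc(OC)c(OC)cc2OCc2ccccc2)CO)c(OCOC)c1OC | intermediate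
15 | 2-[(2S)-3-hydroxy-2-[3,4-dimethoxy-2-(methoxymethoxy)phenyl]propyl]-4,5-dimethoxyphenol | COc1ccc([C@H](Cc2cc(OC)c(OC)cc2O)CO)c(OCOC)c1OC | intermediate
16 | (3S)-3-[3,4-dimethoxy-2-(methoxymethoxy)phenyl]-6,7-dimethoxy-3,4-dihydro-2H-chromene | COc1ccc([C@H]2COc3cc(OC)c(OC)cc3C2)c(OCOC)c1OC | intermediate
17 | 6-[(3S)-6,7-dimethoxy-3,4-dihydro-2H-chromen-3-yl]-2,3-dimethoxyphenol | COc1ccc([C@H]2COc3cc(OC)c(OC)cc3C2)c(O)c1OC | intermediate
18 | 5-[(3S)-6,7-dimethoxy-3,4-dihydro-2H-chromen-3-yl]-2,3-dimethoxycyclohexa-2,5-diene-1,4-dione | COC1=C(OC)C(=O)C([C@H]2COc3cc(OC)c(OC)cc3C2)=CC1=O | target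

**Step count**

Total step count: 10 (steps 1–10). Longest linear sequence: 9 steps (3 to 18, steps 2–10).

**Steps most likely to fail, with fallbacks**

Step 5 (most at risk). The divalent arylpalladium triflate may take the aryl or the vinyl group directly from boron instead of inducing the shift, or the alkylpalladium may undergo β-hydride elimination. Face discrimination may also erode, because each aryl partner carries an ortho oxygen that can coordinate the metal. The fallback gives up catalyst control for auxiliary-controlled enolate alkylation. It sets out from 9 (made from 2 as in step 5) and from 4, and it rejoins the route at 14. Aryllithium 9 opens ethylene oxide (THF, 0 °C to rt, NH4Cl work-up) to give 2-[3,4-dimethoxy-2-(methoxymethoxy)phenyl]ethan-1-ol F1. This is oxidised with TEMPO/PhI(OAc)2 in MeCN/H2O to [3,4-dimethoxy-2-(methoxymethoxy)phenyl]acetic acid F2. PivCl/Et3N converts F2 into the mixed pivalic anhydride F3, which acylates lithiated (4S)-4-benzyl-1,3-oxazolidin-2-one to give (4S)-4-benzyl-3-{[3,4-dimethoxy-2-(methoxymethoxy)phenyl]acetyl}-1,3-oxazolidin-2-one F4. In parallel, 4 is reduced (NaBH4, MeOH) to [2-(benzyloxy)-4,5-dimethoxyphenyl]methanol F5 and brominated (PBr3, Et2O, 0 °C) to 1-(benzyloxy)-2-(bromomethyl)-4,5-dimethoxybenzene F6. Deprotonation of F4 with NaN(SiMe3)2 (THF, −78 °C) gives the chelated sodium Z-enolate F7. Bromide F6 should alkylate F7 on the face remote from the auxiliary benzyl group to give the (2S)-configured imide F8. Cold LiBH4 (Et2O, one equivalent of H2O, 0 °C) removes the auxiliary reductively and gives 14 before the α-aryl centre can epimerise.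

Step 6. The carbenoid may decompose before it reaches the hindered secondary benzylic boron, leaving 11 unchanged, or some of it may survive to insert a second time into the less hindered product boronate. The fallback replaces the carbenoid by a stable vinyl nucleophile and trims the extra carbon afterwards. It sets out from 11 and rejoins at 14. CH2=CHMgBr in THF/DMSO adds to 11 to give the vinyl ate complex F9. I2 induces the stereoretentive 1,2-shift to the β-iodoalkyl boronate F10, and NaOMe/MeOH eliminates boron and iodine (Zweifel olefination) to give 1-[(2R)-1-[2-(benzyloxy)-4,5-dimethoxyphenyl]but-3-en-2-yl]-3,4-dimethoxy-2-(methoxymethoxy)benzene F11. Ozonolysis with one equivalent of ozone (CH2Cl2/MeOH, −78 °C) followed at once by NaBH4 reduces the transient (2S)-3-[2-(benzyloxy)-4,5-dimethoxyphenyl]-2-[3,4-dimethoxy-2-(methoxymethoxy)phenyl]propanal F12 to 14 before its α-aryl centre can racemise.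

Step 10. The lipophilic phenol may be oxidised only slowly by the water-bound radical, and prolonged exposure of the product to the aqueous buffer may allow quinone to quinone-methide tautomerism that erodes C3. The fallback replaces direct radical oxygenation by the classical aminophenol sequence, which ends in acid. It sets out from 17 and rejoins at 18. Phenol 17 couples at C5′ (para to OH) with 4-sulfobenzenediazonium (from sulfanilic acid, NaNO2, HCl) in cold aqueous NaOH to give the azo phenol, sodium 4-[(E)-{5-[(3S)-6,7-dimethoxy-3,4-dihydro-2H-chromen-3-yl]-4-hydroxy-2,3-dimethoxyphenyl}diazenyl]benzenesulfonate F13. Ring A, which carries ethers only, should not couple. Na2S2O4 cleaves the azo bond to 4-amino-6-[(3S)-6,7-dimethoxy-3,4-dihydro-2H-chromen-3-yl]-2,3-dimethoxyphenol F14. FeCl3 in dilute HCl oxidises F14 to the quinone monoimine F15, which hydrolyses in the same flask to 18.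

**Further compounds**

F1 | step 5 | 2-[3,4-dimethoxy-2-(methoxymethoxy)phenyl]ethan-1-ol | OCCc1ccc(OC)c(OC)c1OCOC
F2 | step 5 | [3,4-dimethoxy-2-(methoxymethoxy)phenyl]acetic acid | OC(=O)Cc1ccc(OC)c(OC)c1OCOC
F3 | step 5 | [3,4-dimethoxy-2-(methoxymethoxy)phenyl]acetic pivalic anhydride | CC(C)(C)C(=O)OC(=O)Cc1ccc(OC)c(OC)c1OCOC
F4 | step 5 | (4S)-4-benzyl-3-{[3,4-dimethoxy-2-(methoxymethoxy)phenyl]acetyl}-1,3-oxazolidin-2-one | COCOc1c(CC(=O)N2[C@@H](Cc3ccccc3)COC2=O)ccc(OC)c1OC
F5 | step 5 | [2-(benzyloxy)-4,5-dimethoxyphenyl]methanol | COc1cc(OCc2ccccc2)c(CO)cc1OC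
F6 | step 5 | 1-(benzyloxy)-2-(bromomethyl)-4,5-dimethoxybenzene | COc1cc(OCc2ccccc2)c(CBr)cc1OC
F7 | step 5 | sodium Z-enolate of F4 | [Na+].[O-]/C(=C\c1ccc(OC)c(OC)c1OCOC)N1[C@@H](Cc2ccccc2)COC1=O
F8 | step 5 | (4S)-4-benzyl-3-[(2S)-3-[2-(benzyloxy)-4,5-dimethoxyphenyl]-2-[3,4-dimethoxy-2-(methoxymethoxy)phenyl]propanoyl]-1,3-oxazolidin-2-one | COc1ccc([C@H](Cc2cc(OC)c(OC)cc2OCc2ccccc2)C(=O)N2[C@@H](Cc3ccccc3)COC2=O)c(OCOC)c1OC
F9 | step 6 | bromomagnesium ethenyl[(1S)-2-[2-(benzyloxy)-4,5-dimethoxyphenyl]-1-[3,4-dimethoxy-2-(methoxymethoxy)phenyl]ethyl](2,3-dimethylbutane-2,3-diolato)borate | COc1ccc([C@H](Cc2cc(OC)c(OC)cc2OCc2ccccc2)[B-]2(C=C)OC(C)(C)C(C)(C)O2)c(OCOC)c1OC.[Mg+]Br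
F10 | step 6 | 2-[(3R)-4-[2-(benzyloxy)-4,5-dimethoxyphenyl]-3-[3,4-dimethoxy-2-(methoxymethoxy)phenyl]-1-iodobutan-2-yl]-4,4,5,5-tetramethyl-1,3,2-dioxaborolane (both C2 epimers) | COc1ccc([C@H](Cc2cc(OC)c(OC)cc2OCc2ccccc2)C(CI)B2OC(C)(C)C(C)(C)O2)c(OCOC)c1OC
F11 | step 6 | 1-[(2R)-1-[2-(benzyloxy)-4,5-dimethoxyphenyl]but-3-en-2-yl]-3,4-dimethoxy-2-(methoxymethoxy)benzene | COc1ccc([C@H](Cc2cc(OC)c(OC)cc2OCc2ccccc2)C=C)c(OCOC)c1OC
F12 | step 6 | (2S)-3-[2-(benzyloxy)-4,5-dimethoxyphenyl]-2-[3,4-dimethoxy-2-(methoxymethoxy)phenyl]propanal | COc1ccc([C@H](Cc2cc(OC)c(OC)cc2OCc2ccccc2)C=O)c(OCOC)c1OC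
F13 | step 10 | sodium 4-[(E)-{5-[(3S)-6,7-dimethoxy-3,4-dihydro-2H-chromen-3-yl]-4-hydroxy-2,3-dimethoxyphenyl}diazenyl]benzenesulfonate | COc1c(/N=N/c2ccc(S(=O)(=O)[O-])cc2)cc([C@H]2COc3cc(OC)c(OC)cc3C2)c(O)c1OC.[Na+]
F14 | step 10 | 4-amino-6-[(3S)-6,7-dimethoxy-3,4-dihydro-2H-chromen-3-yl]-2,3-dimethoxyphenol | COc1c(N)cc([C@H]2COc3cc(OC)c(OC)cc3C2)c(O)c1OC
F15 | step 10 | 6-[(3S)-6,7-dimethoxy-3,4-dihydro-2H-chromen-3-yl]-4-imino-2,3-dimethoxycyclohexa-2,5-dien-1-one | COC1=C(OC)C(=O)C([C@H]2COc3cc(OC)c(OC)cc3C2)=CC1=N
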